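## Structural features

The target is a trans-fused Δ3-octalin. Ring A (C1, C2, C3=C4, C4a, C8a) is a cyclohexene and ring B (C4a, C5, C6, C7, C8, C8a) a cyclohexane, joined through the C4a–C8a bond. Seven contiguous ring stereocentres (C1, C2, C4a, C5, C6, C8, C8a) are joined by an eighth in the (R)-sec-butyl group on C2. The C1 acetyl and C2 sec-butyl groups are cis, H4a and H8a are trans-diaxial, the C5 hydroxyl is equatorial, the C6 acyloxy group is axial and cis to it, and the C8 methyl is equatorial. Fragile points are C1 (α to a ketone), the cis-diol monoester (acyl migration) and the (E)-3-methylglutaconate half-ester, whose doubly activated CH2 allows E/Z scrambling and double-bond shift. Any C5 ketone intermediate is β,γ-unsaturated with respect to C3=C4 and can slip into conjugation. The real difficulty is twofold: the sec-butyl centre differs only in methyl versus ethyl and cannot direct anything, yet must be related to seven ring centres; and only the axial C6 oxygen of a cis-diol may be acylated. The key step exploits ring B: oxygen at C5 beside C4a and methyl at C8 beside C8a is exactly the pattern that a 1-siloxy-4-methyl diene leaves on a C4a=C8a dienophile in an ortho-endo Diels–Alder reaction, and the activating aldehyde carbon becomes C4 of ring A.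

## Logic of the disconnections

**30 to 29.** The C–O bonds of the tert-butyl ester and of the dioxolane are cut. The free acid and the C1 methyl ketone are the two groups that would interfere earlier (the ketone in the C5 reduction, the acid in the acylation). One acidic operation reveals both; the demand is an acid mild enough for C1 and the C6 ester.

**29 to 28.** The C5–H bond is cut, so C5 arrives as a ketone while C6 already carries the acyl group. This removes any need to tell two hydroxyls of a cis-diol apart. The forward step needs axial hydride delivery without acyl migration.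

**28 to 23 and 27.** The C6 O–acyl bond is cut, which makes the route convergent. The forward esterification must not isomerise the side-chain alkene or epimerise C6.

**27 back to 24.** 27 comes from 26 by selective ester cleavage. 26 is cut at its sp2–sp3 bond between the alkene carbon and the CH2CO2tBu group, giving 25, whose enol triflate geometry (from 24) fixes the (E)-alkene. The coupling must proceed with retention.

**23 to 21.** The C6–O bond is cut. The enone polarity of 21 dictates that hydrogen goes to C7 and oxygen to C6, so regiochemistry is not in question. The demand is bond formation on the axial (β) side under neutral conditions.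

**21 to 20 to 19.** Only the oxidation level and the silyl group at C5 change. The C5 configuration created in the cycloaddition is erased here, so it need not be correct earlier.

**19 to 18 to 17.** The C3=C4 bond is cut by ring-closing metathesis and the C4=CH2 bond by methylenation. Ring A then comes from two vinyl groups, and the formyl group that activates the cycloaddition is the precursor of C4. The methylenation must be non-basic, because 17 is a β-siloxy aldehyde.

**17 to 14 and 16.** The C4a–C5 and C8–C8a bonds are cut (Diels–Alder). This removes ring B and four stereocentres at once and leaves an acyclic enal and a five-carbon diene. The forward step needs ortho regiochemistry, endo topology and one π-face of 14.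

**16 to 15.** The O–Si bond is cut; γ-enolisation and silylation of 15 give the diene.

**14 back to 11.** The C4a=C8a alkene of 14 is cut by olefination to 13. 13 comes from 12 by oxidation, and 12 from 11 by reductive removal of the auxiliary. The olefination must tolerate a doubly branched, epimerisable aldehyde.

**11 back to 8.** The ketal of 11 is cut to the ketone 10. The bond from C1 to the acetyl carbon is cut to 9, and the C2–vinyl bond to 8. Both stereocentres are set by the same oxazolidinone, so C1 and C2 are fixed in the absolute sense and therefore relative to the sec-butyl centre. A [3,3] construction of the C1–C2 bond from an allylic ester of a ketal-acetic acid would be shorter but was rejected. Its only resident stereocentre (methyl versus ethyl) cannot choose the face, so C1/C2 would form as both pairs relative to the sec-butyl group. Its enolate also carries a β-ketal oxygen that can be expelled.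

**8 back to 5, 1 and 2.** The alkene of 8 is cut by Horner–Wadsworth–Emmons olefination into 7 (from 6, from 5) and 4 (from 1 and 2 through 3). The sec-butyl centre comes from the chiral pool; the forward steps must not racemise the α-branched aldehyde 7.

## Other disconnections considered

**Alternative 1:** The cut is C4a–C8a. In the forward sense the kinetic C4a enolate of the ten-membered dienedione A2 adds across the ring to C8a of its acetyl-bearing enone, and cold protonation at C1 gives the octalinone A1.
- In its favour: one bond closes both rings. A1 already has the C5 ketone, the configured C6 oxygen and the free acetyl group. On this point it is better than the chosen plan, which spends steps 12 to 16 reaching the same ring B pattern.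
- Against it: A2 is a ten-membered ring with a cis alkene, a trisubstituted enone and four stereocentres, and needs a macrocyclisation. Its C2 centre is doubly allylic and γ to the enone, so it is at risk under the base. Enolisation must choose C4a over C6. The face of the transannular attack and the C1 protonation rest on ring conformation, not on a dependable rule.
- Comparison: mechanistically it is more elegant and equal in the endgame (esterify, reduce C5). However, A1 has two free ketones at the reduction stage. The step count to A2 would exceed that to 14, and stereocontrol is less predictable than an endo cycloaddition under reagent control.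

**Alternative 2:** The cut is C1–C8a, made by a 1,2-shift. Photolysis of the diazo ketone A4 in methanol lets C8a migrate to the carbene carbon, contracts the seven-membered ring to ring A, and gives the methyl ester A3.
- In its favour: migration occurs with retention at C8a, so the ring fusion cannot be lost. The C5/C6 cis-diol is secured early as an acetonide; on relative configuration at C5/C6 this is equal to or better than the chosen plan. The C1 ester should settle equatorial, which is the required sense.
- Against it: A4 needs a six–seven fused precursor and a diazo transfer, a detour in ring size. The carbene sits beside C2–H, so a 1,2-hydrogen shift competes with ring contraction. The ester must then be turned into the methyl ketone. The acetonide gives a cis-diol whose axial C6 hydroxyl must be acylated selectively, which is the problem the chosen plan avoids through the C5 ketone.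
- Comparison: structurally it solves the diol configuration well, but it is worse in step economy and in the final differentiation of the two oxygens.

**Alternative 3:** The cuts are C4a–C8a and C7–C8. The 2-siloxy diene of triene A6 adds intramolecularly to its (E)-enoate and gives the silyl enol ether A5; the tether becomes ring A and the cycloadduct ring B.
- In its favour: both rings and three stereocentres form in one step, and the face is set by the tether centres without a chiral catalyst. A5 is the regiodefined enol ether of the C5 ketone, so a Rubottom oxidation would install the C6 hydroxyl directly. On these points it is better than the chosen plan.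
- Against it: C8 must carry an activating ester, which then has to be reduced to a methyl group over several steps at a hindered position. The cis C3=C4 alkene next to the diene in A6 invites a [1,5]-hydrogen shift from C2. The cis/trans fusion selectivity of a decatriene with a Z-alkene in the tether is uncertain. A6 needs the same C1/C2/sec-butyl fragment as 14 plus a stereodefined dienol silyl ether.
- Comparison: it is more convergent in ring construction, but weaker in step economy after the cycloaddition and in the stability of its precursor.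

Key step: step 11

Remark: bicyclic compounds are named with the decalin locants of the target (C1 acetyl-bearing carbon, C2 sec-butyl, C5/C6 oxygens, C8 methyl). The configurations planned for 14 and 17 agree with the target at every centre except C5 of 17, which is epimeric by design.

Assumption: face selection by the oxazaborolidinium ion is taken from the formyl C–H···O binding model for enals, which leaves the C4a-si/C8a-si face of 14 open with the (R)-catalyst; if the model fails for this β-branched enal, the antipodal catalyst is used.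

## Steps

Step 1
Reactants: 1 (4S)-5,5-dimethyl-4-phenyl-1,3-oxazolidin-2-one; 2 (diethoxyphosphoryl)acetic acid
Product: 4 diethyl {2-[(4S)-5,5-dimethyl-2-oxo-4-phenyl-1,3-oxazolidin-3-yl]-2-oxoethyl}phosphonate, via mixed pivalic anhydride 3 (not isolated)
Conditions: 2, t-BuCOCl, Et3N, THF, −20 °C; then 1, LiCl, −20 °C → rt
Reagents that add atoms: none
Why: N-acylation of an oxazolidinone through a mixed pivalic anhydride under LiCl/Et3N; the weak base leaves the phosphonate CH2 and the C4 centre of the auxiliary untouched.

Step 2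
Reactants: 5 (2R)-2-methylbutanoic acid
Product: 6 (2R)-2-methylbutan-1-ol
Conditions: LiAlH4, Et2O, 0 °C → rt
Reagents that add atoms: none
Why: Hydride reduction of a carboxylic acid; the carboxylate formed first cannot enolise, so the stereocentre is kept.

Step 3
Reactants: 6 (2R)-2-methylbutan-1-ol; 4 phosphonate imide
Product: 8 (4S)-5,5-dimethyl-3-[(2E,4R)-4-methylhex-2-enoyl]-4-phenyl-1,3-oxazolidin-2-one, via (2R)-2-methylbutanal 7 (not isolated)
Conditions: DMP, NaHCO3, CH2Cl2, 0 °C; then 4, LiCl, iPr2NEt, MeCN, 0 °C → rt
Reagents that add atoms: none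
Why: Dess–Martin oxidation followed in the same flask by a Masamune–Roush Horner–Wadsworth–Emmons olefination; the weak base and immediate consumption of 7 should protect its α-stereocentre, and the stabilised phosphonate gives the (E)-alkene.

Step 4
Reactants: 8 N-enoyl oxazolidinone
Product: 9 (4S)-3-[(3R,4R)-3-ethenyl-4-methylhexanoyl]-5,5-dimethyl-4-phenyl-1,3-oxazolidin-2-one
Conditions: CH2=CHMgBr, CuBr·SMe2, THF/Me2S, −78 → −20 °C
Reagents that add atoms: vinylmagnesium bromide, C=C[Mg]Br
Why: Cuprate conjugate addition to an N-enoyl oxazolidinone; in the magnesium-chelated s-cis conformer the phenyl group shields one face and vinyl adds to the other, which sets the future C2 under auxiliary control and independently of the methyl/ethyl centre.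

Step 5
Reactants: 9 vinyl adduct
Product: 10 (4S)-3-[(2R,3R,4R)-2-acetyl-3-ethenyl-4-methylhexanoyl]-5,5-dimethyl-4-phenyl-1,3-oxazolidin-2-one
Conditions: LiN(iPr)2, THF, −78 °C; then AcCl, −78 °C
Reagents that add atoms: acetyl chloride, CC(=O)Cl
Why: C-acylation of the chelated (Z)-lithium enolate of an N-acyl oxazolidinone anti to the phenyl group sets the future C1; β-keto imides of this kind resist enolisation because allylic strain holds the C–H bond in the imide plane.

Step 6
Reactants: 10 β-keto imide
Product: 11 (4S)-3-[(2R,3R,4R)-3-ethenyl-4-methyl-2-(2-methyl-1,3-dioxolan-2-yl)hexanoyl]-5,5-dimethyl-4-phenyl-1,3-oxazolidin-2-one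
Conditions: Me3SiOCH2CH2OSiMe3, TMSOTf (cat.), CH2Cl2, −78 → −20 °C
Reagents that add atoms: 1,2-bis(trimethylsilyloxy)ethane, C[Si](C)(C)OCCO[Si](C)(C)C
Why: Noyori ketalisation, chosen because it is aprotic and cold and should leave the non-enolising centre next to the ketone alone.

Step 7
Reactants: 11 ketal imide
Product: 12 (2S,3R,4R)-3-ethenyl-4-methyl-2-(2-methyl-1,3-dioxolan-2-yl)hexan-1-ol
Conditions: LiBH4, MeOH, Et2O, 0 °C → rt
Reagents that add atoms: none
Why: Reductive cleavage of an N-acyl oxazolidinone; the geminal methyl groups of this auxiliary block attack at the ring carbonyl, so hydride should go to the hindered exocyclic carbonyl and 1 is recovered.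

Step 8
Reactants: 12 primary alcohol
Product: 13 (2S,3R,4R)-3-ethenyl-4-methyl-2-(2-methyl-1,3-dioxolan-2-yl)hexanal
Conditions: DMP, NaHCO3, CH2Cl2, 0 °C → rt
Reagents that add atoms: none
Why: Dess–Martin oxidation under bicarbonate buffer; no base strong enough to epimerise the α-centre or to open the β-ketal is present.

Step 9
Reactants: 13 aldehyde
Product: 14 (2E,4R,5R,6R)-5-ethenyl-6-methyl-4-(2-methyl-1,3-dioxolan-2-yl)oct-2-enal
Conditions: Ph3P=CHCHO, toluene, 80 °C
Reagents that add atoms: (triphenylphosphoranylidene)acetaldehyde, O=CC=P(c1ccccc1)(c1ccccc1)c1ccccc1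
Why: Wittig olefination with the stabilised formylmethylene ylide gives the (E)-enal; the ylide is essentially non-basic, so the centre that becomes γ to the aldehyde should keep its configuration.

Step 10
Reactants: 15 (2E)-pent-2-enal
Product: 16 tert-butyl(dimethyl)[(1E,3E)-penta-1,3-dien-1-yloxy]silane
Conditions: TBSOTf, Et3N, Et2O, 0 °C → rt
Reagents that add atoms: tert-butyldimethylsilyl trifluoromethanesulfonate, CC(C)(C)[Si](C)(C)OS(=O)(=O)C(F)(F)F
Why: Soft γ-enolisation and O-silylation of an enal gives the silyl dienol ether, mainly (1E,3E); minor Z isomers reach the s-cis conformation poorly and should stay behind in step 11, where the diene is used in excess.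

Step 11
Reactants: 14 (E)-enal; 16 (1E,3E)-siloxydiene
Product: 17 (1R,2S,5R,6S)-2-{[tert-butyl(dimethyl)silyl]oxy}-6-[(1S,2R,3R)-2-ethenyl-3-methyl-1-(2-methyl-1,3-dioxolan-2-yl)pentyl]-5-methylcyclohex-3-ene-1-carbaldehyde
Conditions: (R)-o-tolyl-CBS-oxazaborolidine (20 mol %), Tf2NH (18 mol %), 16 (2.5 equiv), CH2Cl2, −78 → −40 °C; Et3N quench
Reagents that add atoms: none
Why: Diels–Alder cycloaddition; the closest known type is the oxazaborolidinium-catalysed addition of siloxydienes to α,β-unsaturated aldehydes. The N-protonated oxazaborolidine binds the formyl oxygen of 14 and lowers its LUMO, and the diene adds in a concerted but asynchronous way, its nucleophilic methyl-bearing terminus C8 bonding to the β-carbon C8a ahead of C5 to C4a. Ring B closes as a six-membered carbocycle by [4+2] addition that is suprafacial on both partners; no other ring forms. At C4a and C8a the (E)-geometry of 14 becomes the trans relation of C4 and C1, and the absolute sense is set by the catalyst, which should leave the C4a-si/C8a-si face open. At C5 and C8 the (1E,3E)-geometry of 16 places OTBS and CH3 cis to each other, and the endo position of the Lewis-acid-bound formyl group places both cis to C4, so C5 is formed epimeric to the target on purpose. Ortho regiochemistry follows from the siloxy donor, which makes C8 the nucleophilic terminus. The step needs above all facial selectivity; the two branches on the resident C1 centre (ketal carbon and C2) are of similar bulk, so the intrinsic bias should be small and reagent control should dominate. Addition to C=C instead of open-chain addition to C=O is favoured by the bulky TBS group, the low temperature and the absence of free protic acid.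

Step 12
Reactants: 17 cycloadduct aldehyde
Product: 18 tert-butyl{[(1S,4R,5S,6R)-6-ethenyl-5-[(1S,2R,3R)-2-ethenyl-3-methyl-1-(2-methyl-1,3-dioxolan-2-yl)pentyl]-4-methylcyclohex-2-en-1-yl]oxy}dimethylsilane
Conditions: Tebbe reagent Cp2Ti(μ-CH2)(μ-Cl)AlMe2, pyridine, THF, −40 → 0 °C
Reagents that add atoms: Tebbe reagent, C[Al-]1(C)C[Ti](C2C=CC=C2)(C2C=CC=C2)[Cl+]1
Why: Titanium-mediated (Tebbe) methylenation is non-basic, so the β-siloxy aldehyde should neither epimerise at C4a nor eliminate silanol; ketal, silyl ether and alkenes are inert at this temperature.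

Step 13
Reactants: 18 triene
Product: 19 2-[(1S,2S,4aR,5S,8R,8aS)-2-[(2R)-butan-2-yl]-5-{[tert-butyl(dimethyl)silyl]oxy}-8-methyl-1,2,4a,5,8,8a-hexahydronaphthalen-1-yl]-2-methyl-1,3-dioxolane
Conditions: second-generation Grubbs catalyst RuCl2(=CHPh)(H2IMes)(PCy3) (5 mol %), CH2Cl2, 40 °C
Reagents that add atoms: none
Why: Ring-closing metathesis of the two terminal vinyl groups closes six-membered ring A with loss of ethene; the unstrained cis ring B alkene should not take part, and the trans fusion is already fixed at C4a/C8a.

Step 14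
Reactants: 19 bicyclic silyl ether
Product: 20 (1S,2S,4aR,5S,8R,8aS)-2-[(2R)-butan-2-yl]-8-methyl-1-(2-methyl-1,3-dioxolan-2-yl)-1,2,4a,5,8,8a-hexahydronaphthalen-5-ol
Conditions: TBAF, THF, 0 °C → rt
Reagents that add atoms: none
Why: Fluoride-mediated cleavage of the silyl ether; ketal and alkenes are inert.

Step 15
Reactants: 20 allylic alcohol
Product: 21 (1S,2S,4aR,8R,8aS)-2-[(2R)-butan-2-yl]-8-methyl-1-(2-methyl-1,3-dioxolan-2-yl)-1,4a,8,8a-tetrahydronaphthalen-5(2H)-one
Conditions: DMP, NaHCO3, CH2Cl2, 0 °C
Reagents that add atoms: none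
Why: Dess–Martin oxidation of the allylic alcohol to the enone erases the unwanted C5 configuration; buffered neutral conditions should keep H4a and the C3=C4 bond in place.

Step 16
Reactants: 21 enone
Product: 23 (1S,2S,4aR,6R,8R,8aS)-2-[(2R)-butan-2-yl]-6-hydroxy-8-methyl-1-(2-methyl-1,3-dioxolan-2-yl)-1,4a,6,7,8,8a-hexahydronaphthalen-5(2H)-one, via C6 hydroperoxide 22 (not isolated)
Conditions: Mn(dpm)3 (10 mol %), PhSiH3, O2 (1 atm), iPrOH/CH2Cl2, 0 °C; then P(OEt)3
Reagents that add atoms: dioxygen, O=O
Why: Mn-catalysed hydrogen-atom transfer to C7 of the enone gives the C6 α-keto radical, which is trapped by O2 (Mukaiyama-type reductive α-hydroxylation), and phosphite reduces the hydroperoxide. Bond formation at C6 is expected along the axial β direction, which keeps overlap with the carbonyl and meets only axial hydrogens; the neutral medium should spare H4a and the C3=C4 bond.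

Step 17
Reactants: 24 methyl 3-oxobutanoate
Product: 25 methyl (2E)-3-{[(trifluoromethyl)sulfonyl]oxy}but-2-enoate
Conditions: Tf2O, aq. Me4NOH, hexanes, 5 °C
Reagents that add atoms: trifluoromethanesulfonic anhydride, O=S(=O)(OS(=O)(=O)C(F)(F)F)C(F)(F)F
Why: Stereoselective enol triflation of a β-keto ester; the non-chelating tetramethylammonium enolate should give the (E)-triflate, with the triflate trans to the ester.

Step 18
Reactants: 25 (E)-enol triflate
Product: 26 5-tert-butyl 1-methyl (2E)-3-methylpent-2-enedioate
Conditions: BrZnCH2CO2tBu, Pd(PPh3)4 (5 mol %), THF, rt → 45 °C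
Reagents that add atoms: (2-tert-butoxy-2-oxoethyl)zinc bromide, CC(C)(C)OC(=O)C[Zn]Br
Why: Negishi-type coupling of a Reformatsky reagent with an alkenyl triflate proceeds with retention of alkene geometry, so the CH2CO2tBu group ends up trans to the methyl ester.

Step 19
Reactants: 26 mixed diester
Product: 27 (2E)-5-tert-butoxy-3-methyl-5-oxopent-2-enoic acid
Conditions: Me3SnOH, 1,2-dichloroethane, 70 °C; then aq. KHSO4
Reagents that add atoms: trimethyltin hydroxide, C[Sn](C)(C)O
Why: Methyl ester cleavage with trimethyltin hydroxide, a near-neutral reagent that leaves the tert-butyl ester and should not deprotonate the doubly activated CH2, so the (E)-geometry is kept.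

Step 20
Reactants: 23 α-hydroxy ketone; 27 half-ester acid
Product: 28 5-tert-butyl 1-[(1S,2S,4aR,6R,8R,8aS)-2-[(2R)-butan-2-yl]-8-methyl-1-(2-methyl-1,3-dioxolan-2-yl)-5-oxo-1,2,4a,5,6,7,8,8a-octahydronaphthalen-6-yl] (2E)-3-methylpent-2-enedioate
Conditions: EDC·HCl, DMAP (0.2 equiv), CH2Cl2, −20 → 0 °C
Reagents that add atoms: none
Why: Carbodiimide/DMAP (Steglich) esterification of the C6 hydroxyl while C5 is still a ketone, so no diol has to be differentiated; low temperature and little DMAP are chosen to limit ketene formation from the activated acid and epimerisation at C6.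

Step 21
Reactants: 28 C5 ketone ester
Product: 29 5-tert-butyl 1-[(1S,2S,4aR,5S,6R,8R,8aS)-2-[(2R)-butan-2-yl]-5-hydroxy-8-methyl-1-(2-methyl-1,3-dioxolan-2-yl)-1,2,4a,5,6,7,8,8a-octahydronaphthalen-6-yl] (2E)-3-methylpent-2-enedioate
Conditions: NaBH4, CeCl3·7H2O, MeOH/THF, −78 °C; AcOH quench
Reagents that add atoms: none
Why: Luche-type borohydride reduction; the small hydride should attack C5 axially from the α face (the β side is screened by the axial C6 acyloxy group) and give the equatorial C5 alcohol. The ketal keeps the C1 carbonyl out of reach, and cerium buffering with a cold acidic quench disfavours acyl migration and conjugate reduction.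

Step 22
Reactants: 29 protected precursor
Product: 30 (2E)-5-{[(1S,2S,4aR,5S,6R,8R,8aS)-1-acetyl-2-[(2R)-butan-2-yl]-5-hydroxy-8-methyl-1,2,4a,5,6,7,8,8a-octahydronaphthalen-6-yl]oxy}-3-methyl-5-oxopent-2-enoic acid
Conditions: CF3CO2H/H2O/CH2Cl2, 0 °C → rt
Reagents that add atoms: water, O
Why: Acidolysis; aqueous trifluoroacetic acid hydrolyses the dioxolane and cleaves the tert-butyl ester as isobutene in one operation, and with no base present C1 and the alkene geometry of the side chain should be safe.

## Compound list

1 | (4S)-5,5-dimethyl-4-phenyl-1,3-oxazolidin-2-one | O=C1OC(C)(C)[C@H](c2ccccc2)N1 | starting material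
2 | (diethoxyphosphoryl)acetic acid | CCOP(=O)(OCC)CC(=O)O | starting material
3 | (diethoxyphosphoryl)acetic pivalic anhydride | CCOP(=O)(OCC)CC(=O)OC(=O)C(C)(C)C | intermediate (not isolated)
4 | diethyl {2-[(4S)-5,5-dimethyl-2-oxo-4-phenyl-1,3-oxazolidin-3-yl]-2-oxoethyl}phosphonate | CCOP(=O)(OCC)CC(=O)N1C(=O)OC(C)(C)[C@@H]1c1ccccc1 | intermediate
5 | (2R)-2-methylbutanoic acid | CC[C@@H](C)C(=O)O | starting material
6 | (2R)-2-methylbutan-1-ol | CC[C@@H](C)CO | intermediate
7 | (2R)-2-methylbutanal | CC[C@@H](C)C=O | intermediate (not isolated)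
8 | (4S)-5,5-dimethyl-3-[(2E,4R)-4-methylhex-2-enoyl]-4-phenyl-1,3-oxazolidin-2-one | CC[C@@H](C)/C=C/C(=O)N1C(=O)OC(C)(C)[C@@H]1c1ccccc1 | intermediate
9 | (4S)-3-[(3R,4R)-3-ethenyl-4-methylhexanoyl]-5,5-dimethyl-4-phenyl-1,3-oxazolidin-2-one | CC[C@@H](C)[C@@H](C=C)CC(=O)N1C(=O)OC(C)(C)[C@@H]1c1ccccc1 | intermediate
10 | (4S)-3-[(2R,3R,4R)-2-acetyl-3-ethenyl-4-methylhexanoyl]-5,5-dimethyl-4-phenyl-1,3-oxazolidin-2-one | CC[C@@H](C)[C@@H](C=C)[C@H](C(C)=O)C(=O)N1C(=O)OC(C)(C)[C@@H]1c1ccccc1 | intermediate
11 | (4S)-3-[(2R,3R,4R)-3-ethenyl-4-methyl-2-(2-methyl-1,3-dioxolan-2-yl)hexanoyl]-5,5-dimethyl-4-phenyl-1,3-oxazolidin-2-one | CC[C@@H](C)[C@@H](C=C)[C@H](C2(C)OCCO2)C(=O)N1C(=O)OC(C)(C)[C@@H]1c1ccccc1 | intermediate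
12 | (2S,3R,4R)-3-ethenyl-4-methyl-2-(2-methyl-1,3-dioxolan-2-yl)hexan-1-ol | CC[C@@H](C)[C@@H](C=C)[C@H](C1(C)OCCO1)CO | intermediate
13 | (2S,3R,4R)-3-ethenyl-4-methyl-2-(2-methyl-1,3-dioxolan-2-yl)hexanal | CC[C@@H](C)[C@@H](C=C)[C@H](C1(C)OCCO1)C=O | intermediate
14 | (2E,4R,5R,6R)-5-ethenyl-6-methyl-4-(2-methyl-1,3-dioxolan-2-yl)oct-2-enal | O=C/C=C/[C@@H](C1(C)OCCO1)[C@H](C=C)[C@H](C)CC | intermediate
15 | (2E)-pent-2-enal | CC/C=C/C=O | starting material
16 | tert-butyl(dimethyl)[(1E,3E)-penta-1,3-dien-1-yloxy]silane | C/C=C/C=C/O[Si](C)(C)C(C)(C)C | intermediate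
17 | (1R,2S,5R,6S)-2-{[tert-butyl(dimethyl)silyl]oxy}-6-[(1S,2R,3R)-2-ethenyl-3-methyl-1-(2-methyl-1,3-dioxolan-2-yl)pentyl]-5-methylcyclohex-3-ene-1-carbaldehyde | O=C[C@H]1[C@@H](O[Si](C)(C)C(C)(C)C)C=C[C@@H](C)[C@@H]1[C@@H](C3(C)OCCO3)[C@H](C=C)[C@H](C)CC | intermediate
18 | tert-butyl{[(1S,4R,5S,6R)-6-ethenyl-5-[(1S,2R,3R)-2-ethenyl-3-methyl-1-(2-methyl-1,3-dioxolan-2-yl)pentyl]-4-methylcyclohex-2-en-1-yl]oxy}dimethylsilane | C=C[C@H]1[C@@H](O[Si](C)(C)C(C)(C)C)C=C[C@@H](C)[C@@H]1[C@@H](C3(C)OCCO3)[C@H](C=C)[C@H](C)CC | intermediate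
19 | 2-[(1S,2S,4aR,5S,8R,8aS)-2-[(2R)-butan-2-yl]-5-{[tert-butyl(dimethyl)silyl]oxy}-8-methyl-1,2,4a,5,8,8a-hexahydronaphthalen-1-yl]-2-methyl-1,3-dioxolane | CC[C@@H](C)[C@H]1C=C[C@H]2[C@@H](O[Si](C)(C)C(C)(C)C)C=C[C@@H](C)[C@@H]2[C@H]1C3(C)OCCO3 | intermediate
20 | (1S,2S,4aR,5S,8R,8aS)-2-[(2R)-butan-2-yl]-8-methyl-1-(2-methyl-1,3-dioxolan-2-yl)-1,2,4a,5,8,8a-hexahydronaphthalen-5-ol | CC[C@@H](C)[C@H]1C=C[C@H]2[C@@H](O)C=C[C@@H](C)[C@@H]2[C@H]1C3(C)OCCO3 | intermediate
21 | (1S,2S,4aR,8R,8aS)-2-[(2R)-butan-2-yl]-8-methyl-1-(2-methyl-1,3-dioxolan-2-yl)-1,4a,8,8a-tetrahydronaphthalen-5(2H)-one | CC[C@@H](C)[C@H]1C=C[C@H]2C(=O)C=C[C@@H](C)[C@@H]2[C@H]1C3(C)OCCO3 | intermediate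
22 | (1S,2S,4aR,6R,8R,8aS)-2-[(2R)-butan-2-yl]-6-hydroperoxy-8-methyl-1-(2-methyl-1,3-dioxolan-2-yl)-1,4a,6,7,8,8a-hexahydronaphthalen-5(2H)-one | CC[C@@H](C)[C@H]1C=C[C@H]2C(=O)[C@H](OO)C[C@@H](C)[C@@H]2[C@H]1C3(C)OCCO3 | intermediate (not isolated)
23 | (1S,2S,4aR,6R,8R,8aS)-2-[(2R)-butan-2-yl]-6-hydroxy-8-methyl-1-(2-methyl-1,3-dioxolan-2-yl)-1,4a,6,7,8,8a-hexahydronaphthalen-5(2H)-one | CC[C@@H](C)[C@H]1C=C[C@H]2C(=O)[C@H](O)C[C@@H](C)[C@@H]2[C@H]1C3(C)OCCO3 | intermediate
24 | methyl 3-oxobutanoate | COC(=O)CC(C)=O | starting material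
25 | methyl (2E)-3-{[(trifluoromethyl)sulfonyl]oxy}but-2-enoate | COC(=O)/C=C(\C)OS(=O)(=O)C(F)(F)F | intermediate
26 | 5-tert-butyl 1-methyl (2E)-3-methylpent-2-enedioate | COC(=O)/C=C(\C)CC(=O)OC(C)(C)C | intermediate
27 | (2E)-5-tert-butoxy-3-methyl-5-oxopent-2-enoic acid | OC(=O)/C=C(\C)CC(=O)OC(C)(C)C | intermediate
28 | 5-tert-butyl 1-[(1S,2S,4aR,6R,8R,8aS)-2-[(2R)-butan-2-yl]-8-methyl-1-(2-methyl-1,3-dioxolan-2-yl)-5-oxo-1,2,4a,5,6,7,8,8a-octahydronaphthalen-6-yl] (2E)-3-methylpent-2-enedioate | CC[C@@H](C)[C@H]1C=C[C@H]2C(=O)[C@H](OC(=O)/C=C(\C)CC(=O)OC(C)(C)C)C[C@@H](C)[C@@H]2[C@H]1C3(C)OCCO3 | intermediate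
29 | 5-tert-butyl 1-[(1S,2S,4aR,5S,6R,8R,8aS)-2-[(2R)-butan-2-yl]-5-hydroxy-8-methyl-1-(2-methyl-1,3-dioxolan-2-yl)-1,2,4a,5,6,7,8,8a-octahydronaphthalen-6-yl] (2E)-3-methylpent-2-enedioate | CC[C@@H](C)[C@H]1C=C[C@H]2[C@H](O)[C@H](OC(=O)/C=C(\C)CC(=O)OC(C)(C)C)C[C@@H](C)[C@@H]2[C@H]1C3(C)OCCO3 | intermediate
30 | (2E)-5-{[(1S,2S,4aR,5S,6R,8R,8aS)-1-acetyl-2-[(2R)-butan-2-yl]-5-hydroxy-8-methyl-1,2,4a,5,6,7,8,8a-octahydronaphthalen-6-yl]oxy}-3-methyl-5-oxopent-2-enoic acid | CC[C@@H](C)[C@H]1C=C[C@H]2[C@H](O)[C@H](OC(=O)/C=C(\C)CC(=O)O)C[C@@H](C)[C@@H]2[C@H]1C(C)=O | target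

## Step count and least certain steps

Total step count: 22. Longest linear sequence: 17 steps (5 to 30 through steps 2–9, 11–16 and 20–22); steps 1, 10 and 17–19 are side branches.

**Step 11 (key step).** Most likely to go wrong: insufficient facial selectivity, because the catalyst has to decide against a resident C1 centre that offers no clear help; consumption of the silyl dienol ether by open-chain addition to the activated carbonyl or by desilylation; slow bond formation at the doubly branched β-carbon. Fallback, from 14 and 15, returning at 20: activation is moved from the carbonyl oxygen to an iminium ion and the diene is made acid-stable.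
- 15 is heated with isopropenyl acetate and TsOH to give (1E,3E)-penta-1,3-dien-1-yl acetate F1.
- 14 and F1 are combined with (5S)-5-benzyl-2,2,3-trimethylimidazolidin-4-one hydrochloride in MeCN/H2O; its benzyl group should leave the same si face open, and the product is the acetoxy cycloadduct aldehyde F2.
- Aldehyde-selective, non-basic methylenation (CH2I2, Zn, Ti(OiPr)4) gives the acetoxy triene F3.
- Ring-closing metathesis as in step 13 gives the bicyclic acetate F4, and K2CO3/MeOH methanolysis returns 20.

**Step 16.** Most likely to go wrong: oxygen capture from the equatorial side (C6 epimer), drift of the C3=C4 bond into conjugation with the C5 carbonyl, or hydration of the ring A alkene by the same hydrogen-atom-transfer system. Fallback, from 21, returning at 23: a polar two-stage route. Conjugate reduction of 21 with LiBH(s-Bu)3 at −78 °C and trapping with Me3SiCl/Et3N gives the trimethylsilyl enol ether F5. Rubottom oxidation with dimethyldioxirane at −40 °C (axial epoxidation of the enol ether) and mild acidic work-up returns 23.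

**Step 20.** Most likely to go wrong: loss of a proton from the doubly activated CH2 of the activated acid (ketene formation), which shifts the double bond or scrambles its geometry; amine-induced epimerisation at C6. Fallback, from 27 and 23, returning at 28: an amine-free acyl transfer. 27 is converted with 2,2'-dipyridyl disulfide and PPh3 into S-pyridin-2-yl (2E)-5-tert-butoxy-3-methyl-5-oxopent-2-enethioate F6. F6 is coupled with 23 under thiophilic activation by AgOTf in CH2Cl2 to give 28.

**Step 9.** Most likely to go wrong: sluggish olefination of the doubly branched aldehyde, a second homologation of the product enal, and epimerisation at C1 on prolonged heating. Fallback, from 13, returning at 14: Horner–Wadsworth–Emmons reaction with (EtO)2P(O)CH2CO2Et, LiCl and DBU gives ethyl (2E,4R,5R,6R)-5-ethenyl-6-methyl-4-(2-methyl-1,3-dioxolan-2-yl)oct-2-enoate F7. Reduction with iBu2AlH at −78 °C gives (2E,4R,5R,6R)-5-ethenyl-6-methyl-4-(2-methyl-1,3-dioxolan-2-yl)oct-2-en-1-ol F8, and MnO2 oxidation returns 14.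

**Step 6.** Most likely to go wrong: incomplete ketalisation of the flanked methyl ketone, or Lewis-acid-induced enolisation at C1. Fallback, from 9, returning at 11: the acetyl carbon is introduced already at the ketal level. The titanium enolate of 9 (TiCl4, iPr2NEt, CH2Cl2, −78 °C) is alkylated with trimethyl orthoacetate to give (4S)-3-[(2R,3R,4R)-2-(1,1-dimethoxyethyl)-3-ethenyl-4-methylhexanoyl]-5,5-dimethyl-4-phenyl-1,3-oxazolidin-2-one F9. Exchange with ethylene glycol and pyridinium p-toluenesulfonate returns 11.

## Further compounds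

F1 | step 11 | (1E,3E)-penta-1,3-dien-1-yl acetate | C/C=C/C=C/OC(C)=O
F2 | step 11 | (1S,4R,5S,6R)-5-[(1S,2R,3R)-2-ethenyl-3-methyl-1-(2-methyl-1,3-dioxolan-2-yl)pentyl]-6-formyl-4-methylcyclohex-2-en-1-yl acetate | O=C[C@H]1[C@@H](OC(C)=O)C=C[C@@H](C)[C@@H]1[C@@H](C3(C)OCCO3)[C@H](C=C)[C@H](C)CC
F3 | step 11 | (1S,4R,5S,6R)-6-ethenyl-5-[(1S,2R,3R)-2-ethenyl-3-methyl-1-(2-methyl-1,3-dioxolan-2-yl)pentyl]-4-methylcyclohex-2-en-1-yl acetate | C=C[C@H]1[C@@H](OC(C)=O)C=C[C@@H](C)[C@@H]1[C@@H](C3(C)OCCO3)[C@H](C=C)[C@H](C)CC
F4 | step 11 | (1S,2S,4aR,5S,8R,8aS)-2-[(2R)-butan-2-yl]-8-methyl-1-(2-methyl-1,3-dioxolan-2-yl)-1,2,4a,5,8,8a-hexahydronaphthalen-5-yl acetate | CC[C@@H](C)[C@H]1C=C[C@H]2[C@@H](OC(C)=O)C=C[C@@H](C)[C@@H]2[C@H]1C3(C)OCCO3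
F5 | step 16 | {[(1S,2S,4aR,8R,8aS)-2-[(2R)-butan-2-yl]-8-methyl-1-(2-methyl-1,3-dioxolan-2-yl)-1,2,4a,7,8,8a-hexahydronaphthalen-5-yl]oxy}trimethylsilane | CC[C@@H](C)[C@H]1C=C[C@H]2C(O[Si](C)(C)C)=CC[C@@H](C)[C@@H]2[C@H]1C3(C)OCCO3
F6 | step 20 | S-pyridin-2-yl (2E)-5-tert-butoxy-3-methyl-5-oxopent-2-enethioate | CC(C)(C)OC(=O)C/C(C)=C/C(=O)Sc1ccccn1
F7 | step 9 | ethyl (2E,4R,5R,6R)-5-ethenyl-6-methyl-4-(2-methyl-1,3-dioxolan-2-yl)oct-2-enoate | CCOC(=O)/C=C/[C@@H](C1(C)OCCO1)[C@H](C=C)[C@H](C)CC
F8 | step 9 | (2E,4R,5R,6R)-5-ethenyl-6-methyl-4-(2-methyl-1,3-dioxolan-2-yl)oct-2-en-1-ol | OC/C=C/[C@@H](C1(C)OCCO1)[C@H](C=C)[C@H](C)CC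
F9 | step 6 | (4S)-3-[(2R,3R,4R)-2-(1,1-dimethoxyethyl)-3-ethenyl-4-methylhexanoyl]-5,5-dimethyl-4-phenyl-1,3-oxazolidin-2-one | CC[C@@H](C)[C@@H](C=C)[C@H](C(C)(OC)OC)C(=O)N1C(=O)OC(C)(C)[C@@H]1c1ccccc1
A1 | alternative 1 | trans-fused 1-acetyl-2-[(2R)-butan-2-yl]-6-{[tert-butyl(dimethyl)silyl]oxy}-8-methyl-1,4a,6,7,8,8a-hexahydronaphthalen-5(2H)-one (product of the transannular Michael closure) | CC[C@@H](C)[C@H]1C=C[C@H]2C(=O)[C@H](O[Si](C)(C)C(C)(C)C)C[C@@H](C)[C@@H]2[C@H]1C(C)=O
A2 | alternative 1 | 10-acetyl-1-[(2R)-butan-2-yl]-6-{[tert-butyl(dimethyl)silyl]oxy}-8-methylcyclodeca-2,9-dien-5-one (cis C2=C3, ring-trans C9=C10; ten-membered precursor) | CC[C@@H](C)[C@H]1/C=C\CC(=O)[C@H](O[Si](C)(C)C(C)(C)C)C[C@@H](C)/C=C/1C(C)=O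
A3 | alternative 2 | methyl ester of the trans-octalin C1 carboxylic acid with C5/C6 acetonide (product of the Wolff contraction) | CC[C@@H](C)[C@H]1C=C[C@H]2[C@@H]3OC(C)(C)O[C@@H]3C[C@@H](C)[C@@H]2[C@H]1C(=O)OC
A4 | alternative 2 | α-diazo ketone of the six–seven fused acetonide (diazo carbon = future C1, ketone carbon between it and C8a) | CC[C@@H](C)[C@H]1C=C[C@H]2[C@@H]3OC(C)(C)O[C@@H]3C[C@@H](C)[C@@H]2C(=O)C1=[N+]=[N-]
A5 | alternative 3 | trans-octalin C5 silyl enol ether with C8 methyl ester and C1 dioxolane (product of the intramolecular Diels–Alder reaction) | CC[C@@H](C)[C@H]1C=C[C@H]2C(O[Si](C)(C)C(C)(C)C)=CC[C@@H](C(=O)OC)[C@@H]2[C@H]1C3(C)OCCO3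
A6 | alternative 3 | methyl (2E,4R,5S,6Z,8Z)-5-[(2R)-butan-2-yl]-9-{[tert-butyl(dimethyl)silyl]oxy}-4-(2-methyl-1,3-dioxolan-2-yl)undeca-2,6,8,10-tetraenoate | COC(=O)/C=C/[C@@H](C1(C)OCCO1)[C@H](/C=C\C=C(/O[Si](C)(C)C(C)(C)C)C=C)[C@H](C)CC
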